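**Retrosynthetic overview**
- The strategy rests on one feature of the benzene ring. C2(Br)–C1(CH3)–C6(Br)–C5(Br) is a contiguous four-carbon segment that carries every carbon-bound substituent, and C3(OH)–C4(OH) is a vicinal dioxygenated two-carbon unit.
- Disconnecting C2–C3 and C4–C5 gives 2,3,5-tribromo-4-methylthiophene 1,1-dioxide 5 (four-carbon diene, sulfur lost as SO2) and vinylene carbonate 6 (masked enediol).
- Diene 5 comes from 3-methylthiophene 1 by exhaustive ring bromination and S-oxidation, so the substitution pattern is fixed before the carbocycle exists.
- Ring order: the thiophene and dioxolone rings are purchased, and the six-membered carbocycle is the only ring formed (step 3). Dehydrogenation (step 4) and carbonate hydrolysis (step 5) then give the catechol.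

Key step: step 3

Remark: the target is a planar hexasubstituted benzene with no stereogenic element, so the "single enantiomer" requirement is met trivially. The two stereocentres of the dihydro intermediate 8 are made racemic and are destroyed on aromatization.

**Step 1**
Reactants: 1 3-methylthiophene; 2 bromine
Product: 3 2,3,5-tribromo-4-methylthiophene
Conditions: Br2 (3.3 equiv), CHCl3/AcOH, 0 °C → 60 °C, dark; aq. Na2S2O3 work-up
Reagents that add atoms: bromine (compound 2), BrBr
Why: Electrophilic aromatic bromination fills the two α-positions first and then the one remaining β-position, so exhaustive substitution of the three free ring C–H bonds is unambiguous; excluding light and initiators keeps the methyl group intact.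

**Step 2**
Reactants: 3 2,3,5-tribromo-4-methylthiophene
Product: 5 2,3,5-tribromo-4-methylthiophene 1,1-dioxide, via 2,3,5-tribromo-4-methylthiophene 1-oxide 4 (not isolated)
Conditions: urea·H2O2 (5 equiv), (CF3CO)2O (5 equiv), MeCN, 0 °C → rt; cold aq. NaHCO3 work-up, product stored cold
Reagents that add atoms: urea–hydrogen peroxide, NC(N)=O.OO (oxygen is transferred as peroxytrifluoroacetic acid, OOC(=O)C(F)(F)F, formed in the flask with trifluoroacetic anhydride)
Why: Peroxytrifluoroacetic acid is the established electrophilic oxidant for taking electron-poor halothiophenes through the S-oxide to the S,S-dioxide (sulfide-to-sulfone oxidation), and the four ring substituents should make the non-aromatic sulfone isolable without dimerization.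

**Step 3**
Reactants: 5 2,3,5-tribromo-4-methylthiophene 1,1-dioxide; 6 vinylene carbonate
Product: 8 cis-4,5,7-tribromo-6-methyl-3a,7a-dihydro-1,3-benzodioxol-2-one (racemic), via sulfonyl-bridged cycloadduct 7 (not isolated)
Conditions: 6 (4 equiv), BHT (cat.), PhCl, 100–120 °C, N2 sweep, dark
Reagents that add atoms: none
Why: The non-aromatic, electron-poor dioxide 5 is a locked s-cis diene whose low LUMO pairs with the HOMO of the enediol carbonate 6 in a concerted suprafacial inverse-demand Diels–Alder reaction, giving the 7-thiabicyclo[2.2.1]heptene 7,7-dioxide 7, which loses SO2 by retro-cheletropic extrusion at the reaction temperature to give the cyclohexa-1,3-diene 8. The closest known reaction type is the cycloaddition of tetrahalothiophene 1,1-dioxides with alkenes followed by SO2 extrusion, and vinylene carbonate is an established dienophile for perhalogenated dienes. The six-membered carbocycle is closed by intermolecular [4+2] cycloaddition, in which the C7–C7a and C3a–C4 bonds of 8 (C2–C3 and C4–C5 of the target) form together, and no other ring is closed. The two new stereocentres C3a and C7a are cis because the Z geometry of the cyclic dienophile is transferred suprafacially; they form as a racemate, the endo/exo question disappears with the bridge, and both are erased in step 4. No regiochemistry arises because 6 is symmetric, and the required chemoselectivity (cross-cycloaddition ahead of self-dimerization of 5 and ahead of a second addition to 8) is secured by the fully substituted diene termini of 5, the excess of 6 and the lower reactivity of the hindered sulfone-free diene 8.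

**Step 4**
Reactants: 8 cis-4,5,7-tribromo-6-methyl-3a,7a-dihydro-1,3-benzodioxol-2-one
Product: 9 4,5,7-tribromo-6-methyl-1,3-benzodioxol-2-one
Conditions: DDQ (1.5 equiv), PhCl, 90–110 °C; filter, concentrate, use directly
Reagents that add atoms: none
Why: DDQ dehydrogenation, in which hydride is abstracted from a ring C–H that is both dienylic and α to oxygen and the resulting cation loses a proton, is driven by aromatization; it removes both stereocentres and leaves the aryl bromides, the methyl group and the carbonate untouched.

**Step 5**
Reactants: 9 4,5,7-tribromo-6-methyl-1,3-benzodioxol-2-one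
Product: 10 3,4,6-tribromo-5-methylbenzene-1,2-diol
Conditions: LiOH·H2O (4 equiv), degassed THF/H2O, 0 °C, N2; then 1 M HCl, Na2S2O4 wash
Reagents that add atoms: none
Why: Saponification of a cyclic aryl carbonate (acyl substitution with an electron-poor phenoxide leaving group) is fast at 0 °C, the anaerobic conditions protect the catecholate from oxidation, and acidification releases CO2 and the free catechol.

**Compound list**
1 | 3-methylthiophene | Cc1ccsc1 | starting material
2 | bromine | BrBr | starting material
3 | 2,3,5-tribromo-4-methylthiophene | Cc1c(Br)sc(Br)c1Br | intermediate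
4 | 2,3,5-tribromo-4-methylthiophene 1-oxide (racemic and labile at sulfur; not isolated) | CC1=C(Br)S(=O)C(Br)=C1Br | intermediate
5 | 2,3,5-tribromo-4-methylthiophene 1,1-dioxide | CC1=C(Br)S(=O)(=O)C(Br)=C1Br | intermediate
6 | vinylene carbonate (1,3-dioxol-2-one) | O=C1OC=CO1 | starting material
7 | 4,5,7-tribromo-6-methyl-3a,4,7,7a-tetrahydro-4,7-epithio-1,3-benzodioxol-2-one 8,8-dioxide (racemic; drawn as the adduct with the carbonate anti to the SO2 bridge, the other diastereomer converges; not isolated) | CC1=C(Br)[C@@]2(Br)[C@H]3OC(=O)O[C@H]3[C@]1(Br)S2(=O)=O | intermediate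
8 | cis-4,5,7-tribromo-6-methyl-3a,7a-dihydro-1,3-benzodioxol-2-one (racemic, one enantiomer drawn) | CC1=C(Br)[C@H]2OC(=O)O[C@H]2C(Br)=C1Br | intermediate
9 | 4,5,7-tribromo-6-methyl-1,3-benzodioxol-2-one | Cc1c(Br)c2OC(=O)Oc2c(Br)c1Br | intermediate
10 | 3,4,6-tribromo-5-methylbenzene-1,2-diol | Cc1c(Br)c(O)c(O)c(Br)c1Br | target

**Totals**
Total step count: 5. Longest linear sequence: 5 steps (from 3-methylthiophene 1).

**Steps most likely to fail**

Step 3 (key cycloaddition). The acyl-deactivated enediol may add too slowly, so that thermal decay or self-dimerization of the dioxide, or radical polymerization of the dienophile, overtakes ring formation. The fallback sets out from 5 and changes the two-carbon partner to the more electron-rich cyclic enediol diether 2,3-dihydro-1,4-dioxine (purchased; PhMe, 60–80 °C). The sulfonyl-bridged dioxene cycloadduct F1 should lose SO2 to give cis-5,6,8-tribromo-7-methyl-2,3,4a,8a-tetrahydro-1,4-benzodioxine F2. DDQ in hot PhCl should aromatize this to 5,6,8-tribromo-7-methyl-2,3-dihydro-1,4-benzodioxine F3. BBr3 (CH2Cl2, −78 °C → rt, aqueous work-up) then cleaves both aryl alkyl ether bonds, and the route is rejoined at the target 10.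

Step 4 (dehydrogenation). Hydride abstraction from the electron-poor tribromodiene may be slow, and at the temperature then needed, elimination across a C–O bond (loss of one ring oxygen) could compete with loss of H2. The fallback sets out from 8 and removes the carbonate first (K2CO3 cat., MeOH, 0 °C, neutral work-up) to give cis-3,4,6-tribromo-5-methylcyclohexa-3,5-diene-1,2-diol F4. Oxidation of one allylic alcohol with activated MnO2 (CH2Cl2, rt) gives 2,4,5-tribromo-6-hydroxy-3-methylcyclohexa-2,4-dien-1-one F5 (or its regioisomer, which converges). This ketol tautomerizes spontaneously to the catechol, and a Na2S2O4 wash returns any over-oxidized o-quinone, so the route is rejoined at the target 10.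

Step 2 (S-oxidation). Oxidation may stall at the poorly nucleophilic tribrominated sulfur, or the sulfone may be lost by self-condensation during isolation. The fallback sets out from 3 and avoids the isolated dioxide. mCPBA with BF3·OEt2 (CH2Cl2, −20 °C) in the presence of excess 6 stops at the S-oxide 4, which is itself a reactive cyclic diene and should be captured as the sulfinyl-bridged cycloadduct 4,5,7-tribromo-6-methyl-3a,4,7,7a-tetrahydro-4,7-epithio-1,3-benzodioxol-2-one 8-oxide F6. Warming F6 in PhMe (80–110 °C) expels sulfur monoxide, and the route is rejoined at 8.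

**Further compounds**
F1 | step 3 | 5,6,8-tribromo-7-methyl-2,3,4a,5,8,8a-hexahydro-5,8-epithio-1,4-benzodioxine 9,9-dioxide (racemic, one diastereomer drawn) | CC1=C(Br)[C@@]2(Br)[C@H]3OCCO[C@H]3[C@]1(Br)S2(=O)=O
F2 | step 3 | cis-5,6,8-tribromo-7-methyl-2,3,4a,8a-tetrahydro-1,4-benzodioxine (racemic) | CC1=C(Br)[C@H]2OCCO[C@H]2C(Br)=C1Br
F3 | step 3 | 5,6,8-tribromo-7-methyl-2,3-dihydro-1,4-benzodioxine | Cc1c(Br)c2OCCOc2c(Br)c1Br
F4 | step 4 | cis-3,4,6-tribromo-5-methylcyclohexa-3,5-diene-1,2-diol (racemic) | CC1=C(Br)[C@@H](O)[C@@H](O)C(Br)=C1Br
F5 | step 4 | 2,4,5-tribromo-6-hydroxy-3-methylcyclohexa-2,4-dien-1-one (racemic) | CC1=C(Br)C(=O)[C@@H](O)C(Br)=C1Br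
F6 | step 2 | 4,5,7-tribromo-6-methyl-3a,4,7,7a-tetrahydro-4,7-epithio-1,3-benzodioxol-2-one 8-oxide (racemic; drawn with S=O syn to the carbonate-bearing bridge) | CC1=C(Br)[C@@]2(Br)[C@H]3OC(=O)O[C@H]3[C@]1(Br)[S@@]2=O
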